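The route rests on cutting the O1–C8a bond of the flavone pyranone (ring C). C8a of ring A lies between C8, which carries the future coumarin aryl, and C4a, which carries the C4 acyl carbon. Held as C–F, this single carbon steers both neighbouring metalations and then supplies the leaving group. In the key step the oxygen of a 1,3-diketone enolate attacks that carbon and expels fluoride, so ring C and the placement of O1 next to the 8-aryl group arise in one operation. The precursor is 1-(2-fluoro-4,6-dimethoxyphenyl)-3-(4-methoxyphenyl)propane-1,3-dione bearing a 2,4-dimethoxyphenyl group at C3 of the fluorinated ring. Formylation, Z-selective olefination and global demethylation then complete the coumarin.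

Key step: step 4

Assumption: the target SMILES carries no stereodescriptor, and the biaryl axis is flanked only by small oxygen substituents and one hydrogen, so it is treated as configurationally undefined and no axial control is planned.

Locants: flavone numbering is used for rings A, C and B (ring B primed). The pendant aryl ring D is double-primed, with C1'' bonded to C8.

Step 1
Reactants: 1 1-fluoro-3,5-dimethoxybenzene; 2 1-bromo-2,4-dimethoxybenzene
Product: 5 2-fluoro-2',4,4',6-tetramethoxy-1,1'-biphenyl, via aryllithium 3 (not isolated), via arylzinc chloride 4 (not isolated)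
Conditions: 2,2,6,6-tetramethylpiperidine, n-BuLi, THF, −78 °C; ZnCl2 (THF), −78 °C → rt; 2, Pd(OAc)2 (2 mol %), RuPhos (4 mol %), THF, 65 °C
Reagents that add atoms: none
Why: Directed ortho-metalation followed by Negishi coupling: the hindered lithium amide takes the most acidic ring proton, the one flanked by fluorine and methoxy, exchange to zinc at −78 °C forestalls loss of LiF to an aryne, and a bulky dialkylbiarylphosphine on palladium is suited to a biaryl with three ortho substituents, one of which is the very small fluorine.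

Step 2
Reactants: 5 2-fluoro-2',4,4',6-tetramethoxy-1,1'-biphenyl; 6 N-methoxy-N-methylacetamide
Product: 8 1-[3-(2,4-dimethoxyphenyl)-2-fluoro-4,6-dimethoxyphenyl]ethan-1-one, via lithiated biaryl 7 (not isolated)
Conditions: 2,2,6,6-tetramethylpiperidine, n-BuLi, THF, −78 °C; 6, −78 → 0 °C; then 1 M HCl
Reagents that add atoms: none
Why: Second directed ortho-metalation and Weinreb ketone synthesis: the only remaining proton next to fluorine (between F and OMe on ring A) is clearly more acidic than the two protons lying between methoxy pairs, which a lithium amide at −78 °C should leave alone, and the N-methoxy-N-methylamide stops at the methyl ketone without over-addition.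

Step 3
Reactants: 8 1-[3-(2,4-dimethoxyphenyl)-2-fluoro-4,6-dimethoxyphenyl]ethan-1-one; 9 methyl 4-methoxybenzoate
Product: 10 1-[3-(2,4-dimethoxyphenyl)-2-fluoro-4,6-dimethoxyphenyl]-3-(4-methoxyphenyl)propane-1,3-dione
Conditions: NaH (2.5 equiv), THF, 60 °C; then 1 M HCl
Reagents that add atoms: none
Why: Crossed Claisen condensation: the ester cannot enolise, the hindered methyl ketone is the only carbon acid and is slow to self-condense, irreversible deprotonation of the 1,3-diketone pulls the equilibrium over, and the tightly chelated sodium diketonate in THF should leave the C–F bond intact so that 10 can be isolated.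

Step 4
Reactants: 10 1-[3-(2,4-dimethoxyphenyl)-2-fluoro-4,6-dimethoxyphenyl]-3-(4-methoxyphenyl)propane-1,3-dione
Product: 11 8-(2,4-dimethoxyphenyl)-5,7-dimethoxy-2-(4-methoxyphenyl)-4H-chromen-4-one
Conditions: K2CO3 (2 equiv), dry DMF, 100–120 °C
Reagents that add atoms: none
Why: K2CO3 turns 10 into its potassium enolate, and the oxygen on the anisoyl-side carbon adds to the fluorine-bearing ring carbon (future C8a) to give a Meisenheimer anion whose charge rests on C4a, C6 and C8 and is drained through C4a into the C4 carbonyl before fluoride leaves and ring A rearomatises. The closest known reaction type is the base-mediated intramolecular SNAr (addition–elimination) of ortho-haloaryl 1,3-diketones to chromones and flavones. Ring C closes in a formally 6-endo-trig mode, since the C4a=C8a π bond that accepts the electrons lies inside the new six-membered ring, just as in the oxa-Michael closure of 2'-hydroxychalcones, and attack by the other oxygen or by the central carbon would need a four-membered ring. No stereocentre is created. The selectivity required is displacement of fluoride and not of the methoxy group that is likewise ortho to the ketone, and it is secured by the far faster addition to the strongly polarised C–F carbon and by the poor leaving ability of methoxide, so that O1 ends on the carbon next to the aryl-bearing C8. Both ring A methoxy groups are meta to the C–F carbon and therefore sit on carbons that carry no charge in the adduct, while hot DMF frees the enolate oxygen from the tight metal chelate that keeps it idle in THF in step 3.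

Step 5
Reactants: 11 8-(2,4-dimethoxyphenyl)-5,7-dimethoxy-2-(4-methoxyphenyl)-4H-chromen-4-one
Product: 13 5-[5,7-dimethoxy-2-(4-methoxyphenyl)-4-oxo-4H-chromen-8-yl]-2,4-dimethoxybenzaldehyde, via aryl iminium chloride 12 (not isolated)
Conditions: POCl3 (3 equiv), DMF, 0 → 70 °C; then ice-water
Reagents that add atoms: N,N-dimethylformamide CN(C)C=O; water O
Why: Vilsmeier–Haack formylation: ring D is twisted out of conjugation with the flavone and stays as electron-rich as resorcinol dimethyl ether, whereas rings A, B and C are deactivated by the pyranone carbonyl (more so once its oxygen is complexed in the acidic medium), and within ring D the open C5'' (para to 2''-OMe, ortho to 4''-OMe) is favoured over C3'', which is hemmed in by two methoxy groups.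

Step 6
Reactants: 13 5-[5,7-dimethoxy-2-(4-methoxyphenyl)-4-oxo-4H-chromen-8-yl]-2,4-dimethoxybenzaldehyde
Product: 14 methyl (Z)-3-{5-[5,7-dimethoxy-2-(4-methoxyphenyl)-4-oxo-4H-chromen-8-yl]-2,4-dimethoxyphenyl}prop-2-enoate
Conditions: (CF3CH2O)2P(O)CH2CO2Me, KN(SiMe3)2, 18-crown-6, THF, −78 °C; then 1 M HCl
Reagents that add atoms: methyl 2-[bis(2,2,2-trifluoroethoxy)phosphoryl]acetate COC(=O)CP(=O)(OCC(F)(F)F)OCC(F)(F)F
Why: Still–Gennari variant of the Horner–Wadsworth–Emmons olefination: the electron-poor phosphonate makes elimination from the kinetically favoured adduct faster than its equilibration, so the (Z)-enoate should prevail, which places the ester on the same side as the 4''-oxygen, the geometry that an (E)-cinnamate lacks and that lactonisation demands.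

Step 7
Reactants: 14 methyl (Z)-3-{5-[5,7-dimethoxy-2-(4-methoxyphenyl)-4-oxo-4H-chromen-8-yl]-2,4-dimethoxyphenyl}prop-2-enoate
Product: 16 5,7-dihydroxy-8-(7-hydroxy-2-oxo-2H-chromen-6-yl)-2-(4-hydroxyphenyl)-4H-chromen-4-one, via pentaphenol ester 15 (not isolated)
Conditions: BBr3 (12 equiv), CH2Cl2, −78 °C → rt; then ice-water
Reagents that add atoms: none
Why: Lewis-acid aryl methyl ether cleavage followed by lactonisation: bromide attacks each boron-activated O-methyl carbon so that all five ethers fall, the freed 4''-oxygen lies cis to the ester and closes the coumarin with loss of methanol, any (E)-ester should be funnelled through Lewis-acid-promoted rotation of the push–pull alkene, and the cold non-aqueous medium avoids the Wessely–Moser ring opening and reclosure that hot mineral acid could use to move the aryl group from C8 to C6.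

Compound list
1 | 1-fluoro-3,5-dimethoxybenzene | COc1cc(F)cc(OC)c1 | starting material
2 | 1-bromo-2,4-dimethoxybenzene | COc1ccc(Br)c(OC)c1 | starting material
3 | (2-fluoro-4,6-dimethoxyphenyl)lithium | [Li]c1c(F)cc(OC)cc1OC | intermediate
4 | (2-fluoro-4,6-dimethoxyphenyl)zinc chloride | Cl[Zn]c1c(F)cc(OC)cc1OC | intermediate
5 | 2-fluoro-2',4,4',6-tetramethoxy-1,1'-biphenyl | COc1ccc(c(OC)c1)-c1c(F)cc(OC)cc1OC | intermediate
6 | N-methoxy-N-methylacetamide | CON(C)C(C)=O | starting material
7 | [3-(2,4-dimethoxyphenyl)-2-fluoro-4,6-dimethoxyphenyl]lithium | [Li]c1c(F)c(-c2ccc(OC)cc2OC)c(OC)cc1OC | intermediate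
8 | 1-[3-(2,4-dimethoxyphenyl)-2-fluoro-4,6-dimethoxyphenyl]ethan-1-one | CC(=O)c1c(F)c(-c2ccc(OC)cc2OC)c(OC)cc1OC | intermediate
9 | methyl 4-methoxybenzoate | COC(=O)c1ccc(OC)cc1 | starting material
10 | 1-[3-(2,4-dimethoxyphenyl)-2-fluoro-4,6-dimethoxyphenyl]-3-(4-methoxyphenyl)propane-1,3-dione | COc1ccc(cc1)C(=O)CC(=O)c1c(F)c(-c2ccc(OC)cc2OC)c(OC)cc1OC | intermediate
11 | 8-(2,4-dimethoxyphenyl)-5,7-dimethoxy-2-(4-methoxyphenyl)-4H-chromen-4-one | COc1ccc(cc1)-c1cc(=O)c2c(OC)cc(OC)c(-c3ccc(OC)cc3OC)c2o1 | intermediate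
12 | {5-[5,7-dimethoxy-2-(4-methoxyphenyl)-4-oxo-4H-chromen-8-yl]-2,4-dimethoxybenzylidene}dimethylammonium chloride | COc1ccc(cc1)-c1cc(=O)c2c(OC)cc(OC)c(-c3cc(C=[N+](C)C)c(OC)cc3OC)c2o1.[Cl-] | intermediate
13 | 5-[5,7-dimethoxy-2-(4-methoxyphenyl)-4-oxo-4H-chromen-8-yl]-2,4-dimethoxybenzaldehyde | COc1ccc(cc1)-c1cc(=O)c2c(OC)cc(OC)c(-c3cc(C=O)c(OC)cc3OC)c2o1 | intermediate
14 | methyl (Z)-3-{5-[5,7-dimethoxy-2-(4-methoxyphenyl)-4-oxo-4H-chromen-8-yl]-2,4-dimethoxyphenyl}prop-2-enoate | COc1ccc(cc1)-c1cc(=O)c2c(OC)cc(OC)c(-c3cc(/C=C\C(=O)OC)c(OC)cc3OC)c2o1 | intermediate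
15 | methyl (Z)-3-{5-[5,7-dihydroxy-2-(4-hydroxyphenyl)-4-oxo-4H-chromen-8-yl]-2,4-dihydroxyphenyl}prop-2-enoate (present as its boron aryloxides) | Oc1ccc(cc1)-c1cc(=O)c2c(O)cc(O)c(-c3cc(/C=C\C(=O)OC)c(O)cc3O)c2o1 | intermediate
16 | 5,7-dihydroxy-8-(7-hydroxy-2-oxo-2H-chromen-6-yl)-2-(4-hydroxyphenyl)-4H-chromen-4-one | O=c1ccc2cc(-c3c(O)cc(O)c4c(=O)cc(-c5ccc(O)cc5)oc34)c(O)cc2o1 | target

Total step count: 7. Longest linear sequence: 7 steps (1 → 5 → 8 → 10 → 11 → 13 → 14 → 16).

Steps most likely to fail

1. Step 4 (key step).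
- **What may go wrong:** addition of the enolate oxygen to an electron-rich C–F carbon wedged between ring D and the acyl group may be slow. Retro-Claisen cleavage of the diketone, by traces of water or by dimethylamine from hot DMF, could then compete.
- **Fallback:** the biaryl bond is made last on a ready-made flavone. It sets out from 2 and comes back at 11. Miyaura borylation of 2 (bis(pinacolato)diboron, PdCl2(dppf), KOAc, dioxane, 90 °C) would give 2-(2,4-dimethoxyphenyl)-4,4,5,5-tetramethyl-1,3,2-dioxaborolane F1. Purchased 5,7-dimethoxy-2-(4-methoxyphenyl)-4H-chromen-4-one F2 would be iodinated at its more open C8 (I2, AgOCOCF3, CH2Cl2) to 8-iodo-5,7-dimethoxy-2-(4-methoxyphenyl)-4H-chromen-4-one F3. Suzuki–Miyaura coupling of F1 and F3 (Pd(OAc)2, SPhos, K2CO3, dioxane/water, 90 °C) would deliver 11.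

2. Step 2.
- **What may go wrong:** metalation may spread to the positions between methoxy pairs on ring A or ring D, or the fluorinated aryllithium may lose LiF before it is trapped.
- **Fallback:** electrophilic substitution replaces metalation and the order of bond formation is reversed, which also bypasses step 1. It sets out from 1 and comes back at 8. Friedel–Crafts acetylation of 1 (AcCl, SnCl4, CH2Cl2, 0 °C) should take the less crowded position, ortho to fluorine and para to a methoxy group, giving 1-(2-fluoro-4,6-dimethoxyphenyl)ethan-1-one F4. Iodination (N-iodosuccinimide, CF3CO2H, MeCN) at the more accessible free carbon between F and OMe would give 1-(2-fluoro-3-iodo-4,6-dimethoxyphenyl)ethan-1-one F5. Suzuki–Miyaura coupling of F5 with 2-(2,4-dimethoxyphenyl)-4,4,5,5-tetramethyl-1,3,2-dioxaborolane F1 (Pd(OAc)2, SPhos, K2CO3, dioxane/water) would give 8.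

3. Step 5.
- **What may go wrong:** formylation may spill over to flavone C6. It may also stall, because the acid-complexed pyranone withdraws electron density from ring D.
- **Fallback:** the formyl carbon is placed on ring D before the biaryl bond exists, and the key step is kept. It sets out from arylzinc chloride 4 and comes back at 13. Purchased 5-bromo-2,4-dimethoxybenzaldehyde F6 would be protected (ethylene glycol, TsOH, toluene, reflux) as 2-(5-bromo-2,4-dimethoxyphenyl)-1,3-dioxolane F7. Negishi coupling with 4 under the conditions of step 1 would give 2-[5-(2-fluoro-4,6-dimethoxyphenyl)-2,4-dimethoxyphenyl]-1,3-dioxolane F8. Lithiation next to fluorine as in step 2 would give {3-[5-(1,3-dioxolan-2-yl)-2,4-dimethoxyphenyl]-2-fluoro-4,6-dimethoxyphenyl}lithium F9. Acetylation of F9 with 6, followed by a buffered quench, would give 1-{3-[5-(1,3-dioxolan-2-yl)-2,4-dimethoxyphenyl]-2-fluoro-4,6-dimethoxyphenyl}ethan-1-one F10. Claisen condensation with 9 (NaH, THF, mild NH4Cl work-up) would give 1-{3-[5-(1,3-dioxolan-2-yl)-2,4-dimethoxyphenyl]-2-fluoro-4,6-dimethoxyphenyl}-3-(4-methoxyphenyl)propane-1,3-dione F11. K2CO3 in DMF would close ring C to 8-[5-(1,3-dioxolan-2-yl)-2,4-dimethoxyphenyl]-5,7-dimethoxy-2-(4-methoxyphenyl)-4H-chromen-4-one F12, and aqueous HCl in THF would release 13.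

Further compounds
F1 | step 4 | 2-(2,4-dimethoxyphenyl)-4,4,5,5-tetramethyl-1,3,2-dioxaborolane | COc1ccc(B2OC(C)(C)C(C)(C)O2)c(OC)c1
F2 | step 4 | 5,7-dimethoxy-2-(4-methoxyphenyl)-4H-chromen-4-one (purchased) | COc1ccc(cc1)-c1cc(=O)c2c(OC)cc(OC)cc2o1
F3 | step 4 | 8-iodo-5,7-dimethoxy-2-(4-methoxyphenyl)-4H-chromen-4-one | COc1ccc(cc1)-c1cc(=O)c2c(OC)cc(OC)c(I)c2o1
F4 | step 2 | 1-(2-fluoro-4,6-dimethoxyphenyl)ethan-1-one | CC(=O)c1c(F)cc(OC)cc1OC
F5 | step 2 | 1-(2-fluoro-3-iodo-4,6-dimethoxyphenyl)ethan-1-one | CC(=O)c1c(F)c(I)c(OC)cc1OC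
F6 | step 5 | 5-bromo-2,4-dimethoxybenzaldehyde (purchased) | COc1cc(OC)c(C=O)cc1Br
F7 | step 5 | 2-(5-bromo-2,4-dimethoxyphenyl)-1,3-dioxolane | COc1cc(OC)c(cc1Br)C1OCCO1
F8 | step 5 | 2-[5-(2-fluoro-4,6-dimethoxyphenyl)-2,4-dimethoxyphenyl]-1,3-dioxolane | COc1cc(F)c(c(OC)c1)-c1cc(C2OCCO2)c(OC)cc1OC
F9 | step 5 | {3-[5-(1,3-dioxolan-2-yl)-2,4-dimethoxyphenyl]-2-fluoro-4,6-dimethoxyphenyl}lithium | [Li]c1c(F)c(-c2cc(C3OCCO3)c(OC)cc2OC)c(OC)cc1OC
F10 | step 5 | 1-{3-[5-(1,3-dioxolan-2-yl)-2,4-dimethoxyphenyl]-2-fluoro-4,6-dimethoxyphenyl}ethan-1-one | CC(=O)c1c(F)c(-c2cc(C3OCCO3)c(OC)cc2OC)c(OC)cc1OC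
F11 | step 5 | 1-{3-[5-(1,3-dioxolan-2-yl)-2,4-dimethoxyphenyl]-2-fluoro-4,6-dimethoxyphenyl}-3-(4-methoxyphenyl)propane-1,3-dione | COc1ccc(cc1)C(=O)CC(=O)c1c(F)c(-c2cc(C3OCCO3)c(OC)cc2OC)c(OC)cc1OC
F12 | step 5 | 8-[5-(1,3-dioxolan-2-yl)-2,4-dimethoxyphenyl]-5,7-dimethoxy-2-(4-methoxyphenyl)-4H-chromen-4-one | COc1ccc(cc1)-c1cc(=O)c2c(OC)cc(OC)c(-c3cc(C4OCCO4)c(OC)cc3OC)c2o1
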